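Assumption: the SMILES is read as (1R,4S,7R,7aS) in the ring system and (8R) in the side chain, which puts the angular methyl, the C7 carboxyl, the C4 ester oxygen and the C1 side chain all on one face.

## Retrosynthetic overview

- The enal is unveiled last by oxidation of a primary allylic alcohol, after one acidolysis removes a tert-butyl ester and a silyl ether. The C4 ester comes from Yamaguchi coupling of a γ-hydroxy enone core with (2E,4E,6E,8R)-6,8-dimethyldeca-2,4,6-trienoic acid (Evans methylation, Wittig, vinylogous Horner–Wadsworth–Emmons).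
- The C4 hydroxyl comes from axial γ-hydroxylation of the bicyclic enone through its silyl dienol ether. The C1 side chain comes from α′-alkylation of the enone with a 2-(silyloxymethyl)allyl bromide.
- The cyclopentenone is closed by intramolecular aldol condensation of a 1,4-diketone (methyl ketone onto the cyclohexanone carbonyl).
- The diketone comes from Wacker oxidation of an allyl ketone. Quaternary C7a is set by palladium-catalysed allylation trans to the C7 ester. C7 is set by CBS reduction and hydroxyl-directed hydrogenation of an ene keto ester made by Birch reduction of 3-methoxy-2-methylbenzoic acid.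
- Ring order: the six-membered carbocycle is present from the arene; the five-membered enone ring is formed second.

## Route

Step 1
Reactants: 1 3-methoxy-2-methylbenzoic acid
Product: 3 2-methyl-3-oxocyclohex-1-ene-1-carboxylic acid, via dihydro enol ether acid 2 (not isolated)
Conditions: Li, NH3 (l), t-BuOH, THF, −78 °C; NH4Cl; then 2 M HCl, THF, 60 °C
Reagents that add atoms: water (O)
Why: Birch reduction gives the 1,4-dihydro enol ether, and acid hydrolysis with double-bond migration settles in the doubly conjugated tetrasubstituted ene keto acid; no stereocentre is formed.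

Step 2
Reactants: 3 2-methyl-3-oxocyclohex-1-ene-1-carboxylic acid
Product: 4 tert-butyl 2-methyl-3-oxocyclohex-1-ene-1-carboxylate
Conditions: 2-methylpropene (excess), cat. H2SO4, CH2Cl2, sealed tube, rt
Reagents that add atoms: 2-methylpropene (C=C(C)C)
Why: Acid-catalysed tert-butyl ester formation installs an ester that resists enolisation and Claisen-type acylation in the later base steps.

Step 3
Reactants: 4 tert-butyl 2-methyl-3-oxocyclohex-1-ene-1-carboxylate
Product: 5 tert-butyl (3R)-3-hydroxy-2-methylcyclohex-1-ene-1-carboxylate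
Conditions: (S)-1-methyl-3,3-diphenyltetrahydro-1H,3H-pyrrolo[1,2-c][1,3,2]oxazaborole [(S)-Me-CBS, 15 mol%], catecholborane, toluene, −78 °C; MeOH quench
Reagents that add atoms: none
Why: Corey–Bakshi–Shibata reduction, with the substituted alkenyl arm acting as the large group, delivers hydride to give the (3R)-allylic alcohol while the electron-poor tetrasubstituted alkene and the ester are untouched.

Step 4
Reactants: 5 tert-butyl (3R)-3-hydroxy-2-methylcyclohex-1-ene-1-carboxylate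
Product: 6 tert-butyl (1R,2R,3R)-3-hydroxy-2-methylcyclohexane-1-carboxylate
Conditions: [Ir(cod)(PCy3)(py)]PF6 (5 mol%), H2 (3 atm), CH2Cl2, rt
Reagents that add atoms: none
Why: Hydroxyl-directed homogeneous hydrogenation adds H2 to the tetrasubstituted alkene on the face of the hydroxyl group, which fixes C1 (the later C7) as R.

Step 5
Reactants: 6 tert-butyl (1R,2R,3R)-3-hydroxy-2-methylcyclohexane-1-carboxylate
Product: 7 tert-butyl (1R,2R)-2-methyl-3-oxocyclohexane-1-carboxylate
Conditions: Dess–Martin periodinane, CH2Cl2, rt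
Reagents that add atoms: none
Why: Dess–Martin oxidation returns the ketone without touching C1, which is not enolisable through the ketone (C2 may epimerise but becomes planar in the next step).

Step 6
Reactants: 7 tert-butyl (1R,2R)-2-methyl-3-oxocyclohexane-1-carboxylate
Product: 8 tert-butyl (1R)-2-methyl-3-[(trimethylsilyl)oxy]cyclohex-2-ene-1-carboxylate
Conditions: Me3SiCl, Et3N, DMF, 110 °C
Reagents that add atoms: chlorotrimethylsilane (C[Si](C)(C)Cl)
Why: Thermodynamic silyl enol ether formation favours the tetrasubstituted enol ether toward the methyl-bearing carbon; the minor C3–C4 regioisomer is removed here or after step 7.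

Step 7
Reactants: 8 tert-butyl (1R)-2-methyl-3-[(trimethylsilyl)oxy]cyclohex-2-ene-1-carboxylate
Product: 9 tert-butyl (1R,2S)-2-methyl-3-oxo-2-(prop-2-en-1-yl)cyclohexane-1-carboxylate
Conditions: diallyl carbonate, Pd2(dba)3 (2.5 mol%), PPh3 (12 mol%), Bu4N[Ph3SiF2] (35 mol%), THF, 25 °C
Reagents that add atoms: diallyl carbonate (C=CCOC(=O)OCC=C)
Why: Tsuji–Trost allylation of the fluoride-released enolate occurs at the enol ether carbon and anti to the adjacent pseudoaxial tert-butyl ester, which sets the quaternary centre with the methyl cis to the ester.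

Step 8
Reactants: 9 tert-butyl (1R,2S)-2-methyl-3-oxo-2-(prop-2-en-1-yl)cyclohexane-1-carboxylate
Product: 10 tert-butyl (1R,2S)-2-methyl-3-oxo-2-(2-oxopropyl)cyclohexane-1-carboxylate
Conditions: PdCl2 (10 mol%), CuCl (30 mol%), O2 (1 atm), DMF/H2O 7:1, rt
Reagents that add atoms: water (O)
Why: Tsuji–Wacker oxidation converts the terminal alkene to the methyl ketone with Markovnikov selectivity; ketone and tert-butyl ester are inert.

Step 9
Reactants: 10 tert-butyl (1R,2S)-2-methyl-3-oxo-2-(2-oxopropyl)cyclohexane-1-carboxylate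
Product: 12 tert-butyl (7R,7aS)-7a-methyl-2-oxo-2,4,5,6,7,7a-hexahydro-1H-indene-7-carboxylate, via aldol adduct 11 (not isolated)
Conditions: KOtBu (0.3 equiv), t-BuOH/THF, 0 to 30 °C
Reagents that add atoms: none
Why: Intramolecular aldol addition of the methyl ketone enolate to the ring ketone followed by E1cB dehydration closes the cyclopentenone, the only adduct that can dehydrate, without disturbing C7 or C7a.

Step 10
Reactants: 13 2-methylidenepropane-1,3-diol
Product: 14 2-({[tert-butyl(dimethyl)silyl]oxy}methyl)prop-2-en-1-ol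
Conditions: t-BuMe2SiCl (1 equiv), imidazole, 13 (3 equiv), THF, 0 °C to rt
Reagents that add atoms: tert-butyl(chloro)dimethylsilane (CC(C)(C)[Si](C)(C)Cl)
Why: Statistical monosilylation of the symmetric diol, used in excess, gives the mono silyl ether.

Step 11
Reactants: 14 2-({[tert-butyl(dimethyl)silyl]oxy}methyl)prop-2-en-1-ol
Product: 15 {[2-(bromomethyl)prop-2-en-1-yl]oxy}(tert-butyl)dimethylsilane
Conditions: CBr4, PPh3, CH2Cl2, 0 °C
Reagents that add atoms: tetrabromomethane (BrC(Br)(Br)Br)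
Why: Appel bromination converts the primary allylic alcohol to the bromide under neutral conditions that leave the silyl ether intact.

Step 12
Reactants: 12 tert-butyl (7R,7aS)-7a-methyl-2-oxo-2,4,5,6,7,7a-hexahydro-1H-indene-7-carboxylate; 15 {[2-(bromomethyl)prop-2-en-1-yl]oxy}(tert-butyl)dimethylsilane
Product: 17 tert-butyl (1R,7R,7aS)-1-[2-({[tert-butyl(dimethyl)silyl]oxy}methyl)prop-2-en-1-yl]-7a-methyl-2-oxo-2,4,5,6,7,7a-hexahydro-1H-indene-7-carboxylate, via lithium dienolate 16 (not isolated)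
Conditions: LiN(iPr)2 (1.05 equiv), THF, −78 °C; then 15, DMPU, −78 to −30 °C
Reagents that add atoms: none
Why: Kinetic α′-deprotonation gives the cross-conjugated dienolate, and SN2 enolate alkylation takes place on the face of the angular methyl, away from the larger C7 methine carrying the tert-butyl ester, to set C1 as R.

Step 13
Reactants: 17 tert-butyl (1R,7R,7aS)-1-[2-({[tert-butyl(dimethyl)silyl]oxy}methyl)prop-2-en-1-yl]-7a-methyl-2-oxo-2,4,5,6,7,7a-hexahydro-1H-indene-7-carboxylate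
Product: 18 tert-butyl (1R,7R,7aS)-2-{[tert-butyl(dimethyl)silyl]oxy}-1-[2-({[tert-butyl(dimethyl)silyl]oxy}methyl)prop-2-en-1-yl]-7a-methyl-5,6,7,7a-tetrahydro-1H-indene-7-carboxylate
Conditions: t-BuMe2SiOTf, Et3N, CH2Cl2, −78 to 0 °C
Reagents that add atoms: tert-butyldimethylsilyl trifluoromethanesulfonate (CC(C)(C)[Si](C)(C)OS(=O)(=O)C(F)(F)F)
Why: Soft enolisation removes the accessible pseudoaxial γ-hydrogen at C4 instead of the hindered tertiary C1 hydrogen and gives the linearly conjugated silyl dienol ether.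

Step 14
Reactants: 18 tert-butyl (1R,7R,7aS)-2-{[tert-butyl(dimethyl)silyl]oxy}-1-[2-({[tert-butyl(dimethyl)silyl]oxy}methyl)prop-2-en-1-yl]-7a-methyl-5,6,7,7a-tetrahydro-1H-indene-7-carboxylate
Product: 19 tert-butyl (1R,4S,7R,7aS)-1-[2-({[tert-butyl(dimethyl)silyl]oxy}methyl)prop-2-en-1-yl]-4-hydroxy-7a-methyl-2-oxo-2,4,5,6,7,7a-hexahydro-1H-indene-7-carboxylate
Conditions: mCPBA (1.05 equiv), CH2Cl2, −40 to 0 °C; aq. NaHCO3/Na2S2O3 work-up
Reagents that add atoms: 3-chloroperoxybenzoic acid (OOC(=O)c1cccc(Cl)c1)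
Why: In this vinylogous Rubottom oxidation the peracid attacks the diene terminus C4 axially on the face of the angular methyl, as in the 6β-hydroxylation of steroidal dienol ethers, giving the (4S)-alcohol; the isolated 1,1-disubstituted alkene is far less nucleophilic.

Step 15
Reactants: 20 (4R)-4-benzyl-1,3-oxazolidin-2-one; 21 butanoyl chloride
Product: 22 (4R)-4-benzyl-3-butanoyl-1,3-oxazolidin-2-one
Conditions: Et3N, 4-(dimethylamino)pyridine (10 mol%), CH2Cl2, 0 °C to rt
Reagents that add atoms: none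
Why: N-acylation of the oxazolidinone by the acid chloride under nucleophilic catalysis attaches the chiral auxiliary.

Step 16
Reactants: 22 (4R)-4-benzyl-3-butanoyl-1,3-oxazolidin-2-one
Product: 24 (4R)-4-benzyl-3-[(2R)-2-methylbutanoyl]-1,3-oxazolidin-2-one, via sodium enolate 23 (not isolated)
Conditions: NaN(SiMe3)2, THF, −78 °C; then MeI, −78 °C
Reagents that add atoms: iodomethane (CI)
Why: Evans asymmetric alkylation methylates the chelated Z-enolate on the face opposite the benzyl group, giving the (2R)-2-methylbutanoyl imide.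

Step 17
Reactants: 24 (4R)-4-benzyl-3-[(2R)-2-methylbutanoyl]-1,3-oxazolidin-2-one
Product: 25 (2R)-2-methylbutan-1-ol
Conditions: LiBH4, H2O (1 equiv), Et2O, 0 °C; distillation
Reagents that add atoms: none
Why: Reductive cleavage of the imide releases the primary alcohol without epimerisation and returns the auxiliary.

Step 18
Reactants: 25 (2R)-2-methylbutan-1-ol; 26 ethyl 2-(triphenyl-λ5-phosphanylidene)propanoate
Product: 28 ethyl (2E,4R)-2,4-dimethylhex-2-enoate, via aldehyde 27 (not isolated)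
Conditions: PhI(OAc)2, TEMPO (10 mol%), CH2Cl2, rt; then 26, 40 °C
Reagents that add atoms: none
Why: Base-free TEMPO oxidation gives the configurationally labile aldehyde, and in situ Wittig olefination with the stabilised ylide forms the E-trisubstituted enoate.

Step 19
Reactants: 28 ethyl (2E,4R)-2,4-dimethylhex-2-enoate
Product: 29 (2E,4R)-2,4-dimethylhex-2-en-1-ol
Conditions: iBu2AlH (2.2 equiv), CH2Cl2, −78 °C; Rochelle salt work-up
Reagents that add atoms: none
Why: 1,2-Reduction of the conjugated ester gives the allylic alcohol without touching the alkene or the allylic stereocentre.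

Step 20
Reactants: 29 (2E,4R)-2,4-dimethylhex-2-en-1-ol
Product: 30 (2E,4R)-2,4-dimethylhex-2-enal
Conditions: MnO2 (excess), CH2Cl2, rt
Reagents that add atoms: none
Why: Allylic oxidation with MnO2 gives the enal with retention of the E geometry.

Step 21
Reactants: 30 (2E,4R)-2,4-dimethylhex-2-enal; 31 ethyl (2E)-4-(diethoxyphosphoryl)but-2-enoate
Product: 33 ethyl (2E,4E,6E,8R)-6,8-dimethyldeca-2,4,6-trienoate, via lithiated phosphonate 32 (not isolated)
Conditions: LiN(SiMe3)2, THF, −78 °C; then 30, −78 to 0 °C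
Reagents that add atoms: none
Why: Vinylogous Horner–Wadsworth–Emmons olefination forms the new C4=C5 bond with E geometry and extends the chain to the (2E,4E,6E)-trienoate.

Step 22
Reactants: 33 ethyl (2E,4E,6E,8R)-6,8-dimethyldeca-2,4,6-trienoate
Product: 34 (2E,4E,6E,8R)-6,8-dimethyldeca-2,4,6-trienoic acid
Conditions: LiOH·H2O, THF/H2O, rt; then 1 M HCl to pH 3
Reagents that add atoms: lithium hydroxide ([Li+].[OH-])
Why: Saponification of the ethyl ester gives the acid; the C8 stereocentre is not acidic.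

Step 23
Reactants: 19 tert-butyl (1R,4S,7R,7aS)-1-[2-({[tert-butyl(dimethyl)silyl]oxy}methyl)prop-2-en-1-yl]-4-hydroxy-7a-methyl-2-oxo-2,4,5,6,7,7a-hexahydro-1H-indene-7-carboxylate; 34 (2E,4E,6E,8R)-6,8-dimethyldeca-2,4,6-trienoic acid
Product: 36 tert-butyl (1R,4S,7R,7aS)-1-[2-({[tert-butyl(dimethyl)silyl]oxy}methyl)prop-2-en-1-yl]-4-{[(2E,4E,6E,8R)-6,8-dimethyldeca-2,4,6-trienoyl]oxy}-7a-methyl-2-oxo-2,4,5,6,7,7a-hexahydro-1H-indene-7-carboxylate, via mixed anhydride 35 (not isolated)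
Conditions: 34, 2,4,6-trichlorobenzoyl chloride, Et3N, toluene, rt; then 19, 4-(dimethylamino)pyridine, rt
Reagents that add atoms: none
Why: Yamaguchi esterification acylates the hindered pseudoaxial secondary alcohol through the acylpyridinium ion with retention at C4.

Step 24
Reactants: 36 tert-butyl (1R,4S,7R,7aS)-1-[2-({[tert-butyl(dimethyl)silyl]oxy}methyl)prop-2-en-1-yl]-4-{[(2E,4E,6E,8R)-6,8-dimethyldeca-2,4,6-trienoyl]oxy}-7a-methyl-2-oxo-2,4,5,6,7,7a-hexahydro-1H-indene-7-carboxylate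
Product: 37 (1R,4S,7R,7aS)-4-{[(2E,4E,6E,8R)-6,8-dimethyldeca-2,4,6-trienoyl]oxy}-1-[2-(hydroxymethyl)prop-2-en-1-yl]-7a-methyl-2-oxo-2,4,5,6,7,7a-hexahydro-1H-indene-7-carboxylic acid
Conditions: CF3CO2H/CH2Cl2/H2O 9:9:1, 0 °C to rt
Reagents that add atoms: none
Why: Acidolysis removes the tert-butyl ester and the primary silyl ether in one operation, while the enone, the trienoate and the allylic ester (ionisation disfavoured by the adjacent enone) survive.

Step 25
Reactants: 37 (1R,4S,7R,7aS)-4-{[(2E,4E,6E,8R)-6,8-dimethyldeca-2,4,6-trienoyl]oxy}-1-[2-(hydroxymethyl)prop-2-en-1-yl]-7a-methyl-2-oxo-2,4,5,6,7,7a-hexahydro-1H-indene-7-carboxylic acid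
Product: 38 (1R,4S,7R,7aS)-4-{[(2E,4E,6E,8R)-6,8-dimethyldeca-2,4,6-trienoyl]oxy}-1-(2-formylprop-2-en-1-yl)-7a-methyl-2-oxo-2,4,5,6,7,7a-hexahydro-1H-indene-7-carboxylic acid
Conditions: Dess–Martin periodinane, CH2Cl2, 0 °C to rt
Reagents that add atoms: none
Why: Dess–Martin oxidation of the only remaining alcohol gives the α-methylene aldehyde under mild non-basic conditions compatible with the free acid and the epimerisable C1 centre.

## Compound list

1 | 3-methoxy-2-methylbenzoic acid | COc1cccc(C(=O)O)c1C | starting material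
2 | 3-methoxy-2-methylcyclohexa-2,5-diene-1-carboxylic acid (racemic) | COC1=C(C)C(C(=O)O)C=CC1 | intermediate
3 | 2-methyl-3-oxocyclohex-1-ene-1-carboxylic acid | CC1=C(C(=O)O)CCCC1=O | intermediate
4 | tert-butyl 2-methyl-3-oxocyclohex-1-ene-1-carboxylate | CC1=C(C(=O)OC(C)(C)C)CCCC1=O | intermediate
5 | tert-butyl (3R)-3-hydroxy-2-methylcyclohex-1-ene-1-carboxylate | CC1=C(C(=O)OC(C)(C)C)CCC[C@H]1O | intermediate
6 | tert-butyl (1R,2R,3R)-3-hydroxy-2-methylcyclohexane-1-carboxylate | C[C@H]1[C@H](O)CCC[C@H]1C(=O)OC(C)(C)C | intermediate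
7 | tert-butyl (1R,2R)-2-methyl-3-oxocyclohexane-1-carboxylate (C2 epimerisable) | C[C@H]1C(=O)CCC[C@H]1C(=O)OC(C)(C)C | intermediate
8 | tert-butyl (1R)-2-methyl-3-[(trimethylsilyl)oxy]cyclohex-2-ene-1-carboxylate | CC1=C(O[Si](C)(C)C)CCC[C@H]1C(=O)OC(C)(C)C | intermediate
9 | tert-butyl (1R,2S)-2-methyl-3-oxo-2-(prop-2-en-1-yl)cyclohexane-1-carboxylate | C=CC[C@]1(C)C(=O)CCC[C@H]1C(=O)OC(C)(C)C | intermediate
10 | tert-butyl (1R,2S)-2-methyl-3-oxo-2-(2-oxopropyl)cyclohexane-1-carboxylate | CC(=O)C[C@]1(C)C(=O)CCC[C@H]1C(=O)OC(C)(C)C | intermediate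
11 | tert-butyl (3aR,7R,7aS)-3a-hydroxy-7a-methyl-2-oxooctahydro-1H-indene-7-carboxylate (cis-fused aldol adduct) | C1C(=O)C[C@]2(O)CCC[C@@H](C(=O)OC(C)(C)C)[C@@]21C | intermediate
12 | tert-butyl (7R,7aS)-7a-methyl-2-oxo-2,4,5,6,7,7a-hexahydro-1H-indene-7-carboxylate | C1C(=O)C=C2CCC[C@@H](C(=O)OC(C)(C)C)[C@@]21C | intermediate
13 | 2-methylidenepropane-1,3-diol | C=C(CO)CO | starting material
14 | 2-({[tert-butyl(dimethyl)silyl]oxy}methyl)prop-2-en-1-ol | C=C(CO)CO[Si](C)(C)C(C)(C)C | intermediate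
15 | {[2-(bromomethyl)prop-2-en-1-yl]oxy}(tert-butyl)dimethylsilane | C=C(CBr)CO[Si](C)(C)C(C)(C)C | intermediate
16 | lithium (7R,7aS)-7-(tert-butoxycarbonyl)-7a-methyl-5,6,7,7a-tetrahydro-4H-inden-2-olate (cross-conjugated dienolate of 12) | C1=C([O-])C=C2CCC[C@@H](C(=O)OC(C)(C)C)[C@@]21C.[Li+] | intermediate
17 | tert-butyl (1R,7R,7aS)-1-[2-({[tert-butyl(dimethyl)silyl]oxy}methyl)prop-2-en-1-yl]-7a-methyl-2-oxo-2,4,5,6,7,7a-hexahydro-1H-indene-7-carboxylate | C=C(CO[Si](C)(C)C(C)(C)C)C[C@H]1C(=O)C=C2CCC[C@@H](C(=O)OC(C)(C)C)[C@@]21C | intermediate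
18 | tert-butyl (1R,7R,7aS)-2-{[tert-butyl(dimethyl)silyl]oxy}-1-[2-({[tert-butyl(dimethyl)silyl]oxy}methyl)prop-2-en-1-yl]-7a-methyl-5,6,7,7a-tetrahydro-1H-indene-7-carboxylate | C=C(CO[Si](C)(C)C(C)(C)C)C[C@H]1C(O[Si](C)(C)C(C)(C)C)=CC2=CCC[C@@H](C(=O)OC(C)(C)C)[C@@]21C | intermediate
19 | tert-butyl (1R,4S,7R,7aS)-1-[2-({[tert-butyl(dimethyl)silyl]oxy}methyl)prop-2-en-1-yl]-4-hydroxy-7a-methyl-2-oxo-2,4,5,6,7,7a-hexahydro-1H-indene-7-carboxylate | C=C(CO[Si](C)(C)C(C)(C)C)C[C@H]1C(=O)C=C2[C@@H](O)CC[C@@H](C(=O)OC(C)(C)C)[C@@]21C | intermediate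
20 | (4R)-4-benzyl-1,3-oxazolidin-2-one | O=C1N[C@H](Cc2ccccc2)CO1 | starting material
21 | butanoyl chloride | CCCC(=O)Cl | starting material
22 | (4R)-4-benzyl-3-butanoyl-1,3-oxazolidin-2-one | CCCC(=O)N1[C@H](Cc2ccccc2)COC1=O | intermediate
23 | sodium (Z)-1-[(4R)-4-benzyl-2-oxo-1,3-oxazolidin-3-yl]but-1-en-1-olate | CC/C=C(\[O-])N1[C@H](Cc2ccccc2)COC1=O.[Na+] | intermediate
24 | (4R)-4-benzyl-3-[(2R)-2-methylbutanoyl]-1,3-oxazolidin-2-one | CC[C@@H](C)C(=O)N1[C@H](Cc2ccccc2)COC1=O | intermediate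
25 | (2R)-2-methylbutan-1-ol | CC[C@@H](C)CO | intermediate
26 | ethyl 2-(triphenyl-λ5-phosphanylidene)propanoate | CCOC(=O)C(C)=P(c1ccccc1)(c1ccccc1)c1ccccc1 | starting material
27 | (2R)-2-methylbutanal | CC[C@@H](C)C=O | intermediate
28 | ethyl (2E,4R)-2,4-dimethylhex-2-enoate | CC[C@@H](C)/C=C(\C)C(=O)OCC | intermediate
29 | (2E,4R)-2,4-dimethylhex-2-en-1-ol | CC[C@@H](C)/C=C(\C)CO | intermediate
30 | (2E,4R)-2,4-dimethylhex-2-enal | CC[C@@H](C)/C=C(\C)C=O | intermediate
31 | ethyl (2E)-4-(diethoxyphosphoryl)but-2-enoate | CCOC(=O)/C=C/CP(=O)(OCC)OCC | starting material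
32 | lithium (2E)-1-(diethoxyphosphoryl)-4-ethoxy-4-oxobut-2-en-1-ide | CCOC(=O)/C=C/[CH-]P(=O)(OCC)OCC.[Li+] | intermediate
33 | ethyl (2E,4E,6E,8R)-6,8-dimethyldeca-2,4,6-trienoate | CC[C@@H](C)/C=C(C)/C=C/C=C/C(=O)OCC | intermediate
34 | (2E,4E,6E,8R)-6,8-dimethyldeca-2,4,6-trienoic acid | CC[C@@H](C)/C=C(C)/C=C/C=C/C(=O)O | intermediate
35 | (2E,4E,6E,8R)-6,8-dimethyldeca-2,4,6-trienoic 2,4,6-trichlorobenzoic anhydride | CC[C@@H](C)/C=C(C)/C=C/C=C/C(=O)OC(=O)c1c(Cl)cc(Cl)cc1Cl | intermediate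
36 | tert-butyl (1R,4S,7R,7aS)-1-[2-({[tert-butyl(dimethyl)silyl]oxy}methyl)prop-2-en-1-yl]-4-{[(2E,4E,6E,8R)-6,8-dimethyldeca-2,4,6-trienoyl]oxy}-7a-methyl-2-oxo-2,4,5,6,7,7a-hexahydro-1H-indene-7-carboxylate | C=C(CO[Si](C)(C)C(C)(C)C)C[C@H]1C(=O)C=C2[C@@H](OC(=O)/C=C/C=C/C(C)=C/[C@H](C)CC)CC[C@@H](C(=O)OC(C)(C)C)[C@@]21C | intermediate
37 | (1R,4S,7R,7aS)-4-{[(2E,4E,6E,8R)-6,8-dimethyldeca-2,4,6-trienoyl]oxy}-1-[2-(hydroxymethyl)prop-2-en-1-yl]-7a-methyl-2-oxo-2,4,5,6,7,7a-hexahydro-1H-indene-7-carboxylic acid | C=C(CO)C[C@H]1C(=O)C=C2[C@@H](OC(=O)/C=C/C=C/C(C)=C/[C@H](C)CC)CC[C@@H](C(=O)O)[C@@]21C | intermediate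
38 | (1R,4S,7R,7aS)-4-{[(2E,4E,6E,8R)-6,8-dimethyldeca-2,4,6-trienoyl]oxy}-1-(2-formylprop-2-en-1-yl)-7a-methyl-2-oxo-2,4,5,6,7,7a-hexahydro-1H-indene-7-carboxylic acid (CNP0277819.3) | C=C(C=O)C[C@H]1C(=O)C=C2[C@@H](OC(=O)/C=C/C=C/C(C)=C/[C@H](C)CC)CC[C@@H](C(=O)O)[C@@]21C | target

## Step count and weak points

Total step count: 25. Longest linear sequence: 15 steps (steps 1–9, 12–14, 23–25). The bromide arm (steps 10–11) and the acid arm (steps 15–22) are made separately and join at steps 12 and 23.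

The three steps most likely to fail:

**Step 6.** The thermodynamic enol ether may form with poor regioselectivity because of strain between the C2 methyl and the C1 ester. The fallback sets out from 4 and skips 5–8. A copper hydride 1,4-reduction (Cu(OAc)2, (R)-DTBM-SEGPHOS or its mirror image as fixed by a short screen, Me(EtO)2SiH, toluene, 0 °C) delivers hydride to C1 enantioselectively and leaves the silyl group on the tetrasubstituted enolate. This gives tert-butyl (1R)-3-{[diethoxy(methyl)silyl]oxy}-2-methylcyclohex-2-ene-1-carboxylate F1 as a single regioisomer. F1 enters the same palladium and fluoride allylation with diallyl carbonate and comes back to the route at 9.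

**Step 12.** The bromide may enter on the face away from the angular methyl. The fallback sets out from 12, whose alkylation then gives tert-butyl (1S,7R,7aS)-1-[2-({[tert-butyl(dimethyl)silyl]oxy}methyl)prop-2-en-1-yl]-7a-methyl-2-oxo-2,4,5,6,7,7a-hexahydro-1H-indene-7-carboxylate F2. F2 is deprotonated again (LiN(iPr)2, THF, −78 °C) and the enolate is protonated kinetically with acetic acid at −78 °C. The proton then takes the open face that the bromide took, which turns C1 over; the route is rejoined at 17.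

**Step 14.** The γ-hydroxylation depends on the regiochemistry of the enolisation in step 13 and on axial attack of the peracid. The fallback sets out from 17 and comes back at 36:
- Deconjugation (KOtBu, t-BuOH/THF, inverse quench into cold aqueous acetic acid) gives tert-butyl (1R,7R,7aS)-1-[2-({[tert-butyl(dimethyl)silyl]oxy}methyl)prop-2-en-1-yl]-7a-methyl-2-oxo-2,3,5,6,7,7a-hexahydro-1H-indene-7-carboxylate F3.
- mCPBA epoxidises the trisubstituted C3a=C4 bond on the face away from the angular methyl to give tert-butyl (1R,3aS,4R,7R,7aS)-1-[2-({[tert-butyl(dimethyl)silyl]oxy}methyl)prop-2-en-1-yl]-3a,4-epoxy-7a-methyl-2-oxooctahydro-1H-indene-7-carboxylate F4.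
- Et3N opens the epoxide by β-elimination to tert-butyl (1R,4R,7R,7aS)-1-[2-({[tert-butyl(dimethyl)silyl]oxy}methyl)prop-2-en-1-yl]-4-hydroxy-7a-methyl-2-oxo-2,4,5,6,7,7a-hexahydro-1H-indene-7-carboxylate F5, the 4-epimer of 19.
- Mitsunobu esterification of F5 with acid 34 (PPh3, diisopropyl azodicarboxylate, toluene, 0 °C) inverts C4 and gives 36.

## Further compounds

F1 | step 6 | tert-butyl (1R)-3-{[diethoxy(methyl)silyl]oxy}-2-methylcyclohex-2-ene-1-carboxylate | CC1=C(O[Si](C)(OCC)OCC)CCC[C@H]1C(=O)OC(C)(C)C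
F2 | step 12 | tert-butyl (1S,7R,7aS)-1-[2-({[tert-butyl(dimethyl)silyl]oxy}methyl)prop-2-en-1-yl]-7a-methyl-2-oxo-2,4,5,6,7,7a-hexahydro-1H-indene-7-carboxylate | C=C(CO[Si](C)(C)C(C)(C)C)C[C@@H]1C(=O)C=C2CCC[C@@H](C(=O)OC(C)(C)C)[C@@]21C
F3 | step 14 | tert-butyl (1R,7R,7aS)-1-[2-({[tert-butyl(dimethyl)silyl]oxy}methyl)prop-2-en-1-yl]-7a-methyl-2-oxo-2,3,5,6,7,7a-hexahydro-1H-indene-7-carboxylate | C=C(CO[Si](C)(C)C(C)(C)C)C[C@H]1C(=O)CC2=CCC[C@@H](C(=O)OC(C)(C)C)[C@@]21C
F4 | step 14 | tert-butyl (1R,3aS,4R,7R,7aS)-1-[2-({[tert-butyl(dimethyl)silyl]oxy}methyl)prop-2-en-1-yl]-3a,4-epoxy-7a-methyl-2-oxooctahydro-1H-indene-7-carboxylate | C=C(CO[Si](C)(C)C(C)(C)C)C[C@H]1C(=O)C[C@]23O[C@@H]3CC[C@@H](C(=O)OC(C)(C)C)[C@@]21C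
F5 | step 14 | tert-butyl (1R,4R,7R,7aS)-1-[2-({[tert-butyl(dimethyl)silyl]oxy}methyl)prop-2-en-1-yl]-4-hydroxy-7a-methyl-2-oxo-2,4,5,6,7,7a-hexahydro-1H-indene-7-carboxylate | C=C(CO[Si](C)(C)C(C)(C)C)C[C@H]1C(=O)C=C2[C@H](O)CC[C@@H](C(=O)OC(C)(C)C)[C@@]21C
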